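**Strategy.** The tetrahydrofuran ring (O, C11, C12, C13, C14) is disconnected as a formal [3+2] adduct of the C11=C12 isopropenyl alkene of a trans-fused hydroazulene trienol and a C13–C14–O unit. The route exploits the cis relation of the C6 oxygen to the C7 side chain and the fact that C15 can be a carbonyl: (R)-glycidate is esterified to C6–OH and opened to the iodohydrin. In one operation, photoredox 8-endo radical cyclisation (C12–C13) and transannular capture of the C11 cation by the C14 hydroxyl (O–C11) give a lactone-bridged, necessarily cis tetrahydrofuran. Methyl Grignard then converts the lactone into C15 and C6–OH. The core comes from an Evans aldol, conjugate addition–allylation and two metatheses.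

Key step: step 15

Remark on numbering: C1 and C5 are the ring-fusion carbons (C1 next to C10, which carries the exocyclic methylene; C5 next to C4, which carries the ring methyl), C2 and C3 complete the cyclopentene, C6 is the carbinol carbon, C7 carries the side chain, C8 and C9 are ring CH2 groups; C11 is the quaternary tetrahydrofuran carbon, C12 and C13 its CH2 groups, C14 its CH, C15 the acetoxy-bearing carbon.

Remark on the target: the hydroazulene is taken exactly as drawn, i.e. trans-fused (H1 and H5 anti), with 6-OH cis to the C7 side chain and a cis-2,5 relation of C7 and C15 on the tetrahydrofuran.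

Assumption: potassium (R)-glycidate (19) is taken as a catalogue compound; otherwise it is one operation from commercial methyl (R)-glycidate (KOH, EtOH).

**Step 1**
Reactants: 1 (R)-4-benzyl-1,3-oxazolidin-2-one; 2 hept-6-enoic acid
Product: 4 (R)-4-benzyl-3-(hept-6-enoyl)-1,3-oxazolidin-2-one, via hept-6-enoic pivalic anhydride 3 (not isolated)
Conditions: PivCl, Et3N, THF, −20 °C; then 1, LiCl, −20 °C → rt
Reagents that add atoms: none
Why: N-acylation of the oxazolidinone by the mixed pivalic anhydride should attach the C11/C7–C10/C1 chain to the auxiliary; no stereocentre is formed.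

**Step 2**
Reactants: 4 (R)-4-benzyl-3-(hept-6-enoyl)-1,3-oxazolidin-2-one; 5 acrolein
Product: 7 (R)-4-benzyl-3-[(2R,3S)-3-hydroxy-2-(pent-4-en-1-yl)pent-4-enoyl]-1,3-oxazolidin-2-one, via dibutylboron enolate 6 (not isolated)
Conditions: n-Bu2BOTf, i-Pr2NEt, CH2Cl2, −78 → 0 °C; 5, −78 °C; then H2O2, pH 7 buffer, MeOH
Reagents that add atoms: none
Why: Evans syn aldol: the Z boron enolate should add to acrolein through a chair transition state on the face remote from the benzyl group, setting C7 and C6 in the syn relation that becomes the cis C6–O/C7 side-chain arrangement.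

**Step 3**
Reactants: 7 (R)-4-benzyl-3-[(2R,3S)-3-hydroxy-2-(pent-4-en-1-yl)pent-4-enoyl]-1,3-oxazolidin-2-one
Product: 8 (2R,3S)-3-hydroxy-N-methoxy-N-methyl-2-(pent-4-en-1-yl)pent-4-enamide
Conditions: MeNH(OMe)·HCl, AlMe3, CH2Cl2, −10 → 0 °C
Reagents that add atoms: N,O-dimethylhydroxylamine hydrochloride, CNOC.Cl
Why: aluminium-amide transamination (Weinreb amide formation), assisted by the free β-hydroxyl, should replace the auxiliary without touching C6 or C7.

**Step 4**
Reactants: 8 (2R,3S)-3-hydroxy-N-methoxy-N-methyl-2-(pent-4-en-1-yl)pent-4-enamide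
Product: 9 (2R,3S)-3-[(tert-butyldimethylsilyl)oxy]-N-methoxy-N-methyl-2-(pent-4-en-1-yl)pent-4-enamide
Conditions: TBSOTf, 2,6-lutidine, CH2Cl2, −78 → 0 °C
Reagents that add atoms: tert-butyldimethylsilyl triflate, CC(C)(C)[Si](C)(C)OS(=O)(=O)C(F)(F)F
Why: silylation (TBS ether) masks C6–OH for the organometallic, oxidation and cuprate steps and later steers the conjugate addition.

**Step 5**
Reactants: 9 (2R,3S)-3-[(tert-butyldimethylsilyl)oxy]-N-methoxy-N-methyl-2-(pent-4-en-1-yl)pent-4-enamide
Product: 10 (3R,4S)-4-[(tert-butyldimethylsilyl)oxy]-3-(pent-4-en-1-yl)hex-5-en-2-one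
Conditions: MeMgBr, THF, −20 → 0 °C; aq. NH4Cl
Reagents that add atoms: methylmagnesium bromide, C[Mg]Br
Why: Weinreb ketone synthesis: the chelated tetrahedral adduct should stop at the methyl ketone (C11 with its future methyl group).

**Step 6**
Reactants: 10 (3R,4S)-4-[(tert-butyldimethylsilyl)oxy]-3-(pent-4-en-1-yl)hex-5-en-2-one
Product: 11 tert-butyl(dimethyl){[(3S,4S)-4-(prop-1-en-2-yl)nona-1,8-dien-3-yl]oxy}silane
Conditions: Zn, CH2Br2, TiCl4, THF/CH2Cl2, 0 °C → rt
Reagents that add atoms: dibromomethane, BrCBr
Why: Takai–Lombardo methylenation should turn the ketone into the C11=C12 isopropenyl group under non-basic conditions, so C7 should not epimerise and the β-silyloxy group should not eliminate.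

**Step 7**
Reactants: 11 tert-butyl(dimethyl){[(3S,4S)-4-(prop-1-en-2-yl)nona-1,8-dien-3-yl]oxy}silane
Product: 12 tert-butyl(dimethyl){[(1S,7S)-7-(prop-1-en-2-yl)cyclohept-2-en-1-yl]oxy}silane
Conditions: second-generation Grubbs catalyst (H2IMes)(PCy3)Cl2Ru=CHPh (3 mol %), CH2Cl2 (5 mM), 40 °C
Reagents that add atoms: none
Why: ring-closing metathesis of the two monosubstituted alkenes should close the seven-membered ring at C1=C5, the 1,1-disubstituted isopropenyl group being much less reactive.

**Step 8**
Reactants: 12 tert-butyl(dimethyl){[(1S,7S)-7-(prop-1-en-2-yl)cyclohept-2-en-1-yl]oxy}silane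
Product: 13 (4S,5S)-4-[(tert-butyldimethylsilyl)oxy]-5-(prop-1-en-2-yl)cyclohept-2-en-1-one
Conditions: Rh2(cap)4 (cap = caprolactamate, 1 mol %), t-BuOOH (70% in water), K2CO3, CH2Cl2, rt
Reagents that add atoms: tert-butyl hydroperoxide, CC(C)(C)OO
Why: allylic oxidation (tert-butylperoxyl radical chain) should convert the unhindered ring CH2 at C10 into the enone carbonyl, C6–H being shielded by the silyl ether.

**Step 9**
Reactants: 13 (4S,5S)-4-[(tert-butyldimethylsilyl)oxy]-5-(prop-1-en-2-yl)cyclohept-2-en-1-one
Product: 15 (2R,3S,4R,5S)-2-allyl-4-[(tert-butyldimethylsilyl)oxy]-3,5-di(prop-1-en-2-yl)cycloheptan-1-one, via lithium enolate 14 (not isolated)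
Conditions: [CH2=C(CH3)]2CuLi (from 2-bromopropene, t-BuLi, CuI), Et2O, −78 °C; then allyl iodide, HMPA, THF, −78 → −20 °C
Reagents that add atoms: lithium di(prop-1-en-2-yl)cuprate, [Li+].C=C(C)[Cu-]C(C)=C; allyl iodide, C=CCI
Why: tandem conjugate addition–enolate alkylation: the cuprate should add to C5 anti to the neighbouring silyloxy group (and to the cis C7 substituent), and the regiodefined enolate should be allylated at C1 trans to the new C5 group.

**Step 10**
Reactants: 15 (2R,3S,4R,5S)-2-allyl-4-[(tert-butyldimethylsilyl)oxy]-3,5-di(prop-1-en-2-yl)cycloheptan-1-one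
Product: 16 trans-fused hydroazulenone (C10 ketone, C3=C4 with methyl on C4, 6-OTBS, 7-isopropenyl; 1R,5S,6R,7S in the numbering of the remark)
Conditions: second-generation Hoveyda–Grubbs catalyst (H2IMes)Cl2Ru=CH(C6H4-2-O-i-Pr) (5 mol %), toluene, 80 °C
Reagents that add atoms: none
Why: ring-closing metathesis between the allyl group and the adjacent C5 isopropenyl group should form the trisubstituted cyclopentene, trans-fused because C1 and C5 are trans; the C7 isopropenyl group could only close a larger or tetrasubstituted ring.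

**Step 11**
Reactants: 16 trans-fused hydroazulenone
Product: 17 silyl ether of the trienol (C10 exocyclic methylene; 1R,5S,6R,7S)
Conditions: Zn, CH2Br2, TiCl4, THF/CH2Cl2, 0 °C → rt
Reagents that add atoms: dibromomethane, BrCBr
Why: Takai–Lombardo methylenation should give the exocyclic C10 methylene without base, leaving the epimerisable C1 ring-fusion centre intact.

**Step 12**
Reactants: 17 silyl ether of the trienol
Product: 18 trienol (free C6–OH, C7 isopropenyl, C3=C4, C10 methylene; 1R,5S,6R,7S)
Conditions: Bu4NF, THF, 0 °C → rt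
Reagents that add atoms: none
Why: fluoride-mediated desilylation frees C6–OH.

**Step 13**
Reactants: 18 trienol; 19 potassium (R)-oxirane-2-carboxylate
Product: 21 (R)-glycidate ester of 18 at C6–O, via glycidic trichlorobenzoic anhydride 20 (not isolated)
Conditions: 2,4,6-trichlorobenzoyl chloride, Et3N, THF, 0 °C; then 18, DMAP, toluene, rt
Reagents that add atoms: none
Why: Yamaguchi esterification should acylate the hindered secondary C6–OH; the epoxide carbon that becomes C14 is not touched.

**Step 14**
Reactants: 21 (R)-glycidate ester of 18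
Product: 22 (S)-2-hydroxy-3-iodopropanoate ester of 18 (same spatial arrangement at C14; the descriptor changes because iodine raises the priority of C13)
Conditions: LiI, AcOH, THF, 0 °C → rt
Reagents that add atoms: lithium iodide, [Li+].[I-]
Why: regioselective SN2 opening of the glycidic ester by iodide at the CH2 carbon remote from the carbonyl (C13) gives the iodohydrin; the C14–O bond is not broken, so C14 keeps its configuration.

**Step 15**
Reactants: 22 (S)-2-hydroxy-3-iodopropanoate ester of 18
Product: 23 lactone-bridged tetrahydrofuran (O–C11 and C12–C13 formed; C15 is the lactone carbonyl bound to O6; 1R,5S,6S,7R,11S,14R)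
Conditions: fac-Ir(ppy)3 (2 mol %), 2,6-lutidine, MeCN (5 mM), 450 nm LEDs, rt
Reagents that add atoms: none
Why: Photoexcited fac-Ir(ppy)3 transfers an electron to the C13–I bond; the primary radical adds in 8-endo-trig mode to the CH2 terminus (C12) of the isopropenyl group (the ester can keep its Z geometry in an eight-membered transition state, and attack at the substituted C11 is blocked), and the tertiary C11 radical is oxidised by tetravalent iridium to the cation, which the C14 hydroxyl captures across the ring in a five-membered etherification, the proton going to lutidine. The closest known reaction types are visible-light iodine-atom-transfer and radical–polar crossover carboetherifications of alkenes with alkyl halides and the 8-endo cyclisations of ester-tethered radicals. C14 comes unchanged from (R)-glycidate, and because C14 and C11 end up as bridgeheads joined by the four-atom chain C15(=O)–O–C6–C7, the tetrahydrofuran can only close with C15 and C7 cis, which fixes C11 as S. The step needs chemoselectivity among three alkenes and regioselectivity for C12: the tether reaches the cis-disposed C7 isopropenyl group far more easily than C3=C4 or the C10 methylene, and no external radical trap competes under the redox-neutral conditions.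

**Step 16**
Reactants: 23 lactone-bridged tetrahydrofuran
Product: 25 6,15-di-O-acetate (target bearing an extra acetate on C6–O), via diol 24 (not isolated)
Conditions: MeMgBr (5 equiv), THF, −40 → 0 °C; then Ac2O, DMAP, 0 °C → rt; aq. NH4Cl
Reagents that add atoms: methylmagnesium bromide, C[Mg]Br; acetic anhydride, CC(=O)OC(C)=O
Why: double Grignard addition to the lactone carbonyl should build the dimethylcarbinol at C15 and release the C6 alkoxide, and both magnesium alkoxides are then acetylated in the same flask (O-acylation).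

**Step 17**
Reactants: 25 6,15-di-O-acetate
Product: 26 target, CNP0302132.4 (1R,5S,6S,7R,11S,14R)
Conditions: K2CO3, MeOH, 0 °C → rt
Reagents that add atoms: none
Why: selective methanolysis (transesterification) should cleave the secondary C6 acetate while the hindered tertiary C15 acetate survives.

**Compound list**

1 | (R)-4-benzyl-1,3-oxazolidin-2-one | O=C1N[C@H](Cc2ccccc2)CO1 | starting material
2 | hept-6-enoic acid | C=CCCCCC(=O)O | starting material
3 | hept-6-enoic pivalic anhydride | C=CCCCCC(=O)OC(=O)C(C)(C)C | intermediate (not isolated)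
4 | (R)-4-benzyl-3-(hept-6-enoyl)-1,3-oxazolidin-2-one | C=CCCCCC(=O)N1[C@H](Cc2ccccc2)COC1=O | intermediate
5 | acrolein (prop-2-enal) | C=CC=O | starting material
6 | dibutylboron (Z)-enolate of 4 | CCCCB(CCCC)O/C(N1[C@H](Cc2ccccc2)COC1=O)=C\CCCCC=C | intermediate (not isolated)
7 | (R)-4-benzyl-3-[(2R,3S)-3-hydroxy-2-(pent-4-en-1-yl)pent-4-enoyl]-1,3-oxazolidin-2-one | C=CCCC[C@H]([C@@H](O)C=C)C(=O)N1[C@H](Cc2ccccc2)COC1=O | intermediate
8 | (2R,3S)-3-hydroxy-N-methoxy-N-methyl-2-(pent-4-en-1-yl)pent-4-enamide | C=CCCC[C@H]([C@@H](O)C=C)C(=O)N(C)OC | intermediate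
9 | (2R,3S)-3-[(tert-butyldimethylsilyl)oxy]-N-methoxy-N-methyl-2-(pent-4-en-1-yl)pent-4-enamide | C=CCCC[C@H]([C@@H](O[Si](C)(C)C(C)(C)C)C=C)C(=O)N(C)OC | intermediate
10 | (3R,4S)-4-[(tert-butyldimethylsilyl)oxy]-3-(pent-4-en-1-yl)hex-5-en-2-one | C=CCCC[C@H]([C@@H](O[Si](C)(C)C(C)(C)C)C=C)C(C)=O | intermediate
11 | tert-butyl(dimethyl){[(3S,4S)-4-(prop-1-en-2-yl)nona-1,8-dien-3-yl]oxy}silane | C=CCCC[C@H]([C@@H](O[Si](C)(C)C(C)(C)C)C=C)C(C)=C | intermediate
12 | tert-butyl(dimethyl){[(1S,7S)-7-(prop-1-en-2-yl)cyclohept-2-en-1-yl]oxy}silane | C1CC[C@@H](C(C)=C)[C@@H](O[Si](C)(C)C(C)(C)C)C=C1 | intermediate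
13 | (4S,5S)-4-[(tert-butyldimethylsilyl)oxy]-5-(prop-1-en-2-yl)cyclohept-2-en-1-one | O=C1CC[C@@H](C(C)=C)[C@@H](O[Si](C)(C)C(C)(C)C)C=C1 | intermediate
14 | lithium (3S,4R,5S)-4-[(tert-butyldimethylsilyl)oxy]-3,5-di(prop-1-en-2-yl)cyclohept-1-en-1-olate | [Li+].[O-]C1CC[C@@H](C(C)=C)[C@@H](O[Si](C)(C)C(C)(C)C)[C@H](C(C)=C)C=1 | intermediate (not isolated)
15 | (2R,3S,4R,5S)-2-allyl-4-[(tert-butyldimethylsilyl)oxy]-3,5-di(prop-1-en-2-yl)cycloheptan-1-one | O=C1CC[C@@H](C(C)=C)[C@@H](O[Si](C)(C)C(C)(C)C)[C@H](C(C)=C)[C@H]1CC=C | intermediate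
16 | trans-fused hydroazulenone: C10 ketone, C3=C4 (methyl on C4), 6-OTBS, 7-isopropenyl; (1R,5S,6R,7S) | O=C1CC[C@@H](C(C)=C)[C@@H](O[Si](C)(C)C(C)(C)C)[C@@H]2C(C)=CC[C@@H]12 | intermediate
17 | same skeleton with C10 exocyclic methylene, 6-OTBS; (1R,5S,6R,7S) | C=C1CC[C@@H](C(C)=C)[C@@H](O[Si](C)(C)C(C)(C)C)[C@@H]2C(C)=CC[C@@H]12 | intermediate
18 | trienol: trans-fused hydroazulene, C10 methylene, C3=C4, 6-OH cis to 7-isopropenyl; (1R,5S,6R,7S) | C=C1CC[C@@H](C(C)=C)[C@@H](O)[C@@H]2C(C)=CC[C@@H]12 | intermediate
19 | potassium (R)-oxirane-2-carboxylate (potassium (R)-glycidate) | [K+].[O-]C(=O)[C@H]1CO1 | starting material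
20 | (R)-oxirane-2-carboxylic 2,4,6-trichlorobenzoic anhydride | O=C(OC(=O)[C@H]1CO1)c1c(Cl)cc(Cl)cc1Cl | intermediate (not isolated)
21 | (R)-oxirane-2-carboxylate (glycidate) ester of 18 at C6–O | C=C1CC[C@@H](C(C)=C)[C@@H](OC(=O)[C@H]3CO3)[C@@H]2C(C)=CC[C@@H]12 | intermediate
22 | (S)-2-hydroxy-3-iodopropanoate ester of 18 at C6–O | C=C1CC[C@@H](C(C)=C)[C@@H](OC(=O)[C@H](O)CI)[C@@H]2C(C)=CC[C@@H]12 | intermediate
23 | lactone-bridged tetrahydrofuran: O bridges C14 and C11, C15(=O)–O–C6 lactone; (1R,5S,6S,7R,11S,14R) | C=C1CC[C@@H]([C@]3(C)CC[C@@H](O3)C4=O)[C@@H](O4)[C@@H]2C(C)=CC[C@@H]12 | intermediate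
24 | diol (6-OH and 15-OH; present as its bis(bromomagnesium) alkoxide) | C=C1CC[C@@H]([C@]2(C)CC[C@H](C(C)(C)O)O2)[C@@H](O)[C@@H]2C(C)=CC[C@@H]12 | intermediate (not isolated)
25 | 6,15-di-O-acetate | C=C1CC[C@@H]([C@]2(C)CC[C@H](C(C)(C)OC(C)=O)O2)[C@@H](OC(C)=O)[C@@H]2C(C)=CC[C@@H]12 | intermediate
26 | CNP0302132.4; (1R,5S,6S,7R,11S,14R) | C=C1CC[C@@H]([C@]2(C)CC[C@H](C(C)(C)OC(C)=O)O2)[C@@H](O)[C@@H]2C(C)=CC[C@@H]12 | target

**Step count and risks**

Total step count: 17. Longest linear sequence: 17 steps (1 and 2 to 26); 5 and 19 enter as purchased building blocks.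

Most likely to fail, in this order:

Step 15. The 8-endo ring closure is slow for an unstabilised primary radical, so the radical may return to the iodide or be reduced before it cyclises; the tertiary cation may also be intercepted by the ester carbonyl oxygen or lose a proton instead of being captured by the C14 hydroxyl. The fallback separates the two bond formations. It sets out from 22: iodine-atom-transfer radical cyclisation (Bu6Sn2, sun lamp, benzene, high dilution) should give the eight-membered lactone carrying the tertiary C11 iodide F1 as a mixture at C11; silver-assisted ionisation (AgOTf, 2,6-di-tert-butylpyridine, CH2Cl2, −40 °C) then lets the C14 hydroxyl close the ether under the same bridging constraint, coming back to the route at 23.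

Step 8. Hydrogen abstraction may be poorly site-selective (C6–H next to the silyl ether, C7–H, the isopropenyl methyl) and the enone may be over-oxidised. The fallback avoids C–H oxidation by carrying the C10 carbon in from the start as a nitrile. It sets out from 1, acylated with commercial 4-cyanobutanoic acid in place of 2, and repeats the operations of steps 1 to 6: these should give in turn the N-acyl oxazolidinone F2, the syn aldol adduct F3, the Weinreb amide F4, its silyl ether F5, the methyl ketone F6 (MeMgBr at −20 °C spares the nitrile) and the isopropenyl nitrile F7. Addition of vinyllithium to the nitrile and mild acidic hydrolysis of the ketimine give the vinyl ketone F8, and ring-closing metathesis of its two vinyl groups (second-generation Hoveyda–Grubbs catalyst, CH2Cl2, 40 °C) closes the enone directly, coming back to the route at 13.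

Step 9. Alkylation of the cuprate-derived enolate may be sluggish, allowing proton transfer, polyallylation or loss of facial selectivity at C1. The fallback sets out from 13: after the same cuprate addition the enolate is trapped on oxygen with allyl chloroformate to give the allyl enol carbonate F9; Pd(PPh3)4-catalysed decarboxylative allylation (Tsuji allylation, THF, rt) then delivers the allyl group regiospecifically to C1 from the face opposite the C5 substituent, coming back to the route at 15.

**Further compounds**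

F1 | step 15 | eight-membered lactone of 22 with C12–C13 formed and iodine on C11 (C11 epimers) | C=C1CC[C@@H]3[C@@H](OC(=O)[C@H](O)CCC3(C)I)[C@@H]2C(C)=CC[C@@H]12
F2 | step 8 | (R)-4-benzyl-3-(4-cyanobutanoyl)-1,3-oxazolidin-2-one | N#CCCCC(=O)N1[C@H](Cc2ccccc2)COC1=O
F3 | step 8 | (R)-4-benzyl-3-[(2R,3S)-2-(2-cyanoethyl)-3-hydroxypent-4-enoyl]-1,3-oxazolidin-2-one | N#CCC[C@H]([C@@H](O)C=C)C(=O)N1[C@H](Cc2ccccc2)COC1=O
F4 | step 8 | (2R,3S)-2-(2-cyanoethyl)-3-hydroxy-N-methoxy-N-methylpent-4-enamide | N#CCC[C@H]([C@@H](O)C=C)C(=O)N(C)OC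
F5 | step 8 | tert-butyldimethylsilyl ether of F4 | N#CCC[C@H]([C@@H](O[Si](C)(C)C(C)(C)C)C=C)C(=O)N(C)OC
F6 | step 8 | (4R,5S)-4-acetyl-5-[(tert-butyldimethylsilyl)oxy]hept-6-enenitrile | N#CCC[C@H]([C@@H](O[Si](C)(C)C(C)(C)C)C=C)C(C)=O
F7 | step 8 | (4S,5S)-5-[(tert-butyldimethylsilyl)oxy]-4-(prop-1-en-2-yl)hept-6-enenitrile | N#CCC[C@H]([C@@H](O[Si](C)(C)C(C)(C)C)C=C)C(C)=C
F8 | step 8 | (6S,7S)-7-[(tert-butyldimethylsilyl)oxy]-6-(prop-1-en-2-yl)nona-1,8-dien-3-one | C=CC(=O)CC[C@H]([C@@H](O[Si](C)(C)C(C)(C)C)C=C)C(C)=C
F9 | step 9 | allyl enol carbonate of the conjugate adduct (allyl carbonate of enolate 14) | C=CCOC(=O)OC1CC[C@@H](C(C)=C)[C@@H](O[Si](C)(C)C(C)(C)C)[C@H](C(C)=C)C=1
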